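## The problem

The target 17 is 5,7-dihydroxy-6,8-dimethyl-2-pentadecyl-4H-chromen-4-one. Its benzene ring A carries a substituent on every carbon (OH at C5 and C7, methyl at C6 and C8, the ring oxygen at C8a, the carbonyl carbon C4 at C4a) and is fused to a 4-pyranone whose C2 bears an unbranched C15 chain. There is no stereocentre, so the task is one of connectivity: a hexasubstituted arene with alternating oxygen and carbon substituents must be made without regiochemical ambiguity, and the 1,3-dioxygenated unit C2–C3–C4 must be attached and closed through O1. Placing the two methyl groups by late C-methylation of a phloroglucinol suffers from O- versus C-alkylation and over-alkylation to dienones, so they are better brought in before ring A is aromatic. The free dimethylphloroglucinol nucleus oxidises readily in base and air, the 4-pyranone opens under strong nucleophiles, and an unmasked chain of five carbonyl-level carbons would fold in several ways. Read as C8a, C8, C7, C6, C5, C4a, C4, C3, C2, the skeleton is a pentaketide methylated at C6 and C8, and ring A is what an intramolecular Claisen condensation between C4a and an ester carbon C8a delivers. C2–C4 can be stored as a 3-pentadecylisoxazole (C4 as isoxazole C5, C2 as isoxazole C3), which blocks every aldol folding and also acidifies the C4a methylene. Ring A of the cyclised product is symmetric about the C4a–C7 axis, so either phenol flanking C4a closes the pyranone to the same chromone. The only stereocentres on the way, C6 and C8 of the open chain, are epimerisable and vanish on aromatisation.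

## Retrosynthesis

The pyranone ring of 17 is cut first, at O1–C2. Behind it stands the vinylogous amide 16, which is the N–O cleavage product of the 5-aryl-3-pentadecylisoxazole 15. This is preferred to cuts at C2–C3 or C3–C4, which would leave an aryl ketone and bring olefination or acyl-transfer chemistry onto a hindered, electron-rich arene. 15 keeps every carbon of the target. The forward reaction must reduce only the N–O bond; the acid closure has no regiochemical choice because ring A is symmetric.

Ring A of 15 is opened at C4a–C8a through its triketo tautomer 14. Cutting here, rather than at C4a–C4 (acylation or coupling on a preformed C-dimethylated triol arene) or inside the C5–C8 segment, turns the arene into the open-chain diketo ester 13. In 13 the methyl groups already sit on C6 and C8, and C4a is the one methylene activated by both a ketone and the heteroaryl ring. The forward step must form the carbon–carbon bond in preference to the lactone and must not cleave the chain by retro-Claisen reaction.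

13 is cut at C5–C6 into the isoxazolylacetic acid 9 (activated as the N-acylimidazole 11) and the dianion 12 of the purchased keto ester 10. The neighbouring cut at C4a–C5 would use the lithiated isoxazole 8 as nucleophile and a diester of the whole C5–C8a unit as electrophile. It looks shorter, but it pairs a very basic carbanion with a partner carrying two far more acidic protons, so proton transfer would replace acylation. In the chosen polarity the basic partner 12 is the cheap one and can be used in excess. Compound 10 brings C6, C7, C8, C8a and both methyl groups. The forward reaction needs γ-selective acylation of the dianion, faster than deprotonation of 11.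

9 is cut between the side-chain methylene C4a and the carboxyl carbon C5, leading back to 5-methyl-3-pentadecylisoxazole 7 through its lateral anion 8 and a carboxylation. Bringing the acetic acid unit in with the dipolarophile is kept as a fallback. Metalation is preferred because the 5-methyl group of a 3,5-dialkylisoxazole is by far its most acidic position.

The isoxazole of 7 is cut at O1–C5 and C3–C4 into the nitrile oxide 5 and the enol acetate 3, a liquid dipolarophile at the oxidation level of a terminal C3 alkyne. The adduct 6 aromatises by losing its acetoxy group. Condensing an unsymmetrical 1,3-diketone with an N–O reagent would give both regioisomers, whereas the dipole fixes the chain on C3 and the methyl on C5. 5 comes from the oxime 2 through the hydroximoyl chloride 4, and 2 from hexadecanal 1. The cycloaddition has to outrun dimerisation of the unhindered nitrile oxide.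

## Roads not taken

Alternative 1: The cut is at C4a–C4 and C4–C3, with ring A bought as a protected arene. In the forward key step the aryl iodide A2, the terminal alkyne A3 and one carbonyl carbon are joined by a palladium-catalysed carbonylative Sonogashira coupling to the aryl alkynyl ketone A1. Acid would then remove the methoxymethyl ethers and a freed phenol would add 6-endo-dig to give the chromone.
- Merits: highly convergent, all target carbons assembled in one catalytic step, and probably one or two steps shorter than the chosen route if the C-dimethylated arene can be bought.
- Weak points: A2 is an electron-rich iodide flanked by two alkoxy groups, so oxidative addition to zerovalent palladium is slow and the hindered acyl-palladium must outpace direct, non-carbonylative alkynylation. Making A2 needs selective C-dimethylation, three protections and an iodination. The ynone can also close 5-exo to an aurone.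
- Comparison: this road is better in convergence and likely in step count. The chosen plan sets against it that the methyl groups arrive with the chain (from 10), that it needs no protecting group, no hindered cross-coupling and no toxic gas, and that the pyranone closure from 16 has only one mode.

Alternative 2: The cut is at C2=C3 of the pyranone. In the forward key step the keto-stabilised ylide A5 attacks the carbonyl of its own neighbouring aryl ester and expels phosphine oxide, giving the chromone dimethyl ether A4.
- Merits: the intramolecular ester Wittig closure is a dependable, neutral chromone synthesis without regiochemical ambiguity, and probably more predictable than a Claisen folding.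
- Weak points: the route is linear on the arene. A pentasubstituted hydroxyacetophenone with two O-methyl and two C-methyl groups and one distinguished phenol must be made, then acylated, brominated, converted to the phosphonium salt and cyclised. A4 still needs double O-demethylation; the C5 ether next to the carbonyl is easy, but the C7 ether between two methyl groups needs a strong boron trihalide that also threatens the pyranone.
- Comparison: the key step of this road is the safer one. The chosen plan is shorter, carries no protecting group and ends without an ether cleavage.

Alternative 3: The cut is at C4a–C5, with ring A built by a pericyclic cascade on a preformed 4-pyranone. Heating the cyclobutenone A7 opens the four-membered ring to a dienylketene, whose ketene carbon bonds to the pyranone carbon C4a in a 6-electron electrocyclisation; tautomerisation gives A6.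
- Merits: neutral thermal conditions, every substituent placed by the structure of A7, no C- versus O-acylation question, and differentiated oxygens at C5 and C7, which would help analogue work.
- Weak points: A7 is about as complex as the target and needs ketene–alkoxyalkyne [2+2] chemistry on a pyranonyl-substituted ketene. The electrocyclisation must engage a double bond of a quasi-aromatic vinylogous ester. A6 still has to lose an ethyl ether flanked by two methyl groups.
- Comparison: this road is better in regiochemical certainty, but the symmetry of 15 makes that advantage unnecessary here. The chosen plan reaches the same ring from a purchased keto ester in fewer steps and without a final deprotection.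

Key step: step 5

Assumption: 13 is drawn as the triketo form; it should exist as a mixture of diastereomers and enol tautomers that all converge in step 5, and 2 is used as its E/Z mixture.

## Route

Step 1
Reactants: 1 hexadecanal
Product: 2 hexadecanal oxime (E/Z mixture)
Conditions: NH2OH·HCl, NaOAc, EtOH/H2O, rt
Reagents that add atoms: hydroxylamine hydrochloride, Cl.NO
Why: Oxime formation from an unhindered aliphatic aldehyde is fast and clean; both oxime isomers are usable because step 2 removes the C=N geometry.

Step 2
Reactants: 2 hexadecanal oxime; 3 isopropenyl acetate
Product: 7 5-methyl-3-pentadecylisoxazole, via N-hydroxyhexadecanimidoyl chloride 4 (not isolated), via hexadecanenitrile oxide 5 (not isolated), via 5-acetoxy-5-methyl-3-pentadecyl-2-isoxazoline 6 (not isolated)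
Conditions: NCS, DMF, rt; 3 (8 equiv), Et3N (slow addition), CH2Cl2, 0 °C → rt; then cat. p-TsOH, toluene, 80 °C
Reagents that add atoms: none
Why: NCS chlorinates the aldoxime to 4 (the only compound that carries its chlorine), Et3N eliminates HCl to the nitrile oxide 5, and the Huisgen 1,3-dipolar cycloaddition to the 1,1-disubstituted enol acetate places the dipole oxygen on the oxygen-bearing carbon, so 6 has methyl and acetoxy at C5. Loss of acetic acid aromatises 6, which makes 3 a liquid propyne equivalent; slow base addition and excess 3 should hold back furoxan dimerisation.

Step 3
Reactants: 7 5-methyl-3-pentadecylisoxazole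
Product: 9 (3-pentadecylisoxazol-5-yl)acetic acid, via [(3-pentadecylisoxazol-5-yl)methyl]lithium 8 (not isolated)
Conditions: n-BuLi, THF, −78 °C; cannulated onto excess solid CO2 in THF; 1 M HCl
Reagents that add atoms: carbon dioxide, O=C=O
Why: Lateral lithiation of a 3,5-dialkylisoxazole occurs at the 5-alkyl group, whose anion is delocalised through C4 onto nitrogen, well ahead of the 3-alkyl CH2 or C4–H; the ring should not open because C3 is substituted. Inverse quench into excess CO2 carboxylates 8 before it can deprotonate the more acidic product.

Step 4
Reactants: 9 (3-pentadecylisoxazol-5-yl)acetic acid; 10 methyl 2-methyl-3-oxopentanoate (racemic)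
Product: 13 methyl 2,4-dimethyl-3,5-dioxo-6-(3-pentadecylisoxazol-5-yl)hexanoate (diastereomer mixture), via 1-(imidazol-1-yl)-2-(3-pentadecylisoxazol-5-yl)ethanone 11 (not isolated), via dilithiated methyl 2-methyl-3-oxopentanoate 12 (not isolated)
Conditions: 9, CDI, THF, rt, CO2 purged with argon; 10 (3.5 equiv), LiN(i-Pr)2 (7.2 equiv), THF, 0 °C; solution of 11 added at −78 °C, then −30 °C; cold 1 M HCl
Reagents that add atoms: none
Why: This is a Huckin–Weiler γ-acylation: the β-keto ester dianion 12 reacts at its terminal, most basic carbon with the N-acylimidazole 11 (CDI supplies only the leaving group), a pairing well used for precursors of 4-hydroxy-3,5-dimethyl-2-pyranones. The excess of cheap dianion absorbs the imidazole N–H set free by CDI and the acidic protons of the product, and acylation at −78 °C should outrun proton transfer from the CH2 of 11. Cold acidic quench and quick chromatography are meant to keep 13 from lactonising.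

Step 5
Reactants: 13 methyl 2,4-dimethyl-3,5-dioxo-6-(3-pentadecylisoxazol-5-yl)hexanoate
Product: 15 2,4-dimethyl-6-(3-pentadecylisoxazol-5-yl)benzene-1,3,5-triol, via 2,4-dimethyl-6-(3-pentadecylisoxazol-5-yl)cyclohexane-1,3,5-trione 14 (not isolated)
Conditions: Mg(OMe)2 (5 equiv), MeOH, reflux, argon; then 1 M HCl, 0 °C
Reagents that add atoms: none
Why: Mg(OMe)2 reversibly enolises 13; the C4a carbanion, stabilised by the C5 ketone and the isoxazole, adds to the ester carbon C8a, methoxide leaves, and the trione 14 tautomerises at once to the aromatic triol 15 as its magnesium phenoxide, which makes the sequence irreversible. The closest known reactions are the Mg(OMe)2-mediated Claisen cyclisation of 3,5,7-triketo esters to acylphloroglucinols and the Dieckmann closure of 6-aryl-5-oxohexanoates to 2-arylcyclohexane-1,3-diones. Ring A closes in a 6-(enolexo)-exo-trig acyl substitution. No stereocentre is formed and the two epimerisable centres of 13 (C6, C8) are erased, so the diastereomer mixture converges. The step needs carbon–carbon closure to win over other foldings and over O-acylation: the isoxazole holds C2 and C4 at a masked, non-electrophilic level, so no aldol closure to a six-membered carbocycle exists and the Claisen mode is the only one. O-Acylation by the C5 enol oxygen to the 4-hydroxy-2-pyranone is the real competitor; under methoxide that lactone should reopen, as related 6-(2-oxoalkyl)-4-hydroxy-2-pyranones are converted to phloroglucinols by magnesium alkoxide, whereas aromatisation of 14 is a sink. Magnesium chelation keeps the C5/C7 and C7/C8a dicarbonyl units enolised and so protects them from retro-Claisen cleavage. Because 15 is symmetric about the C4a–C7 axis, the later pyranone closure has no regiochemical question.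

Step 6
Reactants: 15 2,4-dimethyl-6-(3-pentadecylisoxazol-5-yl)benzene-1,3,5-triol
Product: 17 5,7-dihydroxy-6,8-dimethyl-2-pentadecyl-4H-chromen-4-one, via (Z)-3-amino-1-(2,4,6-trihydroxy-3,5-dimethylphenyl)octadec-2-en-1-one 16 (not isolated)
Conditions: Mo(CO)6 (1 equiv), wet MeCN, 80 °C, argon; filtration through Celite; then 2 M HCl, EtOH, 70 °C
Reagents that add atoms: none
Why: Zerovalent molybdenum cleaves the isoxazole N–O bond reductively with water as proton source, the standard unmasking to a vinylogous amide, and free phenols are tolerated. In acid a flanking phenol adds to the protonated enaminone at C2 (6-endo-trig) and ammonia is lost, the known closure of 2-hydroxyaryl β-enaminones to chromones. Both phenols ortho to the acyl group are equivalent, so only 17 can form.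

## Compound list

1 | hexadecanal | CCCCCCCCCCCCCCCC=O | starting material
2 | hexadecanal oxime (E/Z mixture) | CCCCCCCCCCCCCCCC=NO | intermediate
3 | isopropenyl acetate (prop-1-en-2-yl acetate) | CC(=C)OC(C)=O | starting material
4 | N-hydroxyhexadecanimidoyl chloride | CCCCCCCCCCCCCCCC(Cl)=NO | intermediate
5 | hexadecanenitrile oxide | CCCCCCCCCCCCCCCC#[N+][O-] | intermediate
6 | 5-methyl-3-pentadecyl-4,5-dihydroisoxazol-5-yl acetate (5-acetoxy-5-methyl-3-pentadecyl-2-isoxazoline, racemic) | CCCCCCCCCCCCCCCC1=NOC(C)(OC(C)=O)C1 | intermediate
7 | 5-methyl-3-pentadecylisoxazole | CCCCCCCCCCCCCCCc1cc(C)on1 | intermediate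
8 | [(3-pentadecylisoxazol-5-yl)methyl]lithium | [Li]Cc1cc(CCCCCCCCCCCCCCC)no1 | intermediate
9 | (3-pentadecylisoxazol-5-yl)acetic acid | OC(=O)Cc1cc(CCCCCCCCCCCCCCC)no1 | intermediate
10 | methyl 2-methyl-3-oxopentanoate (racemic) | CCC(=O)C(C)C(=O)OC | starting material
11 | 1-(imidazol-1-yl)-2-(3-pentadecylisoxazol-5-yl)ethanone | O=C(Cc1cc(CCCCCCCCCCCCCCC)no1)n1ccnc1 | intermediate
12 | dilithiated methyl 2-methyl-3-oxopentanoate (dianion, dilithium salt) | [Li+].[Li+].C[CH-]C([O-])=C(C)C(=O)OC | intermediate
13 | methyl 2,4-dimethyl-3,5-dioxo-6-(3-pentadecylisoxazol-5-yl)hexanoate (mixture of diastereomers and enol tautomers) | COC(=O)C(C)C(=O)C(C)C(=O)Cc1cc(CCCCCCCCCCCCCCC)no1 | intermediate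
14 | 2,4-dimethyl-6-(3-pentadecylisoxazol-5-yl)cyclohexane-1,3,5-trione (stereoisomer mixture) | CCCCCCCCCCCCCCCc1cc(on1)C1C(=O)C(C)C(=O)C(C)C1=O | intermediate
15 | 2,4-dimethyl-6-(3-pentadecylisoxazol-5-yl)benzene-1,3,5-triol | CCCCCCCCCCCCCCCc1cc(on1)-c1c(O)c(C)c(O)c(C)c1O | intermediate
16 | (Z)-3-amino-1-(2,4,6-trihydroxy-3,5-dimethylphenyl)octadec-2-en-1-one | CCCCCCCCCCCCCCC/C(N)=C/C(=O)c1c(O)c(C)c(O)c(C)c1O | intermediate
17 | 5,7-dihydroxy-6,8-dimethyl-2-pentadecyl-4H-chromen-4-one | CCCCCCCCCCCCCCCc1cc(=O)c2c(O)c(C)c(O)c(C)c2o1 | target

## Step count and risks

Total: 6 steps. Longest linear sequence: 6 steps (1 → 2 → 7 → 9 → 13 → 15 → 17); 3 and 10 are purchased.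

Step 5 (key step). The most likely failure is O-acylation outrunning C-acylation. C4a–H is several pK units less acidic than C6–H and C8–H, so the substrate rests as a chelated bis-enolate whose ester is deactivated, and lactonisation to the 4-hydroxy-2-pyranone or retro-Claisen cleavage by methoxide may consume the material before the small equilibrium share of C4a carbanion closes the ring. Fallback: ring A would be bought and the isoxazole grown on it. Setting out from oxime 2, the nitrile oxide 5 (generated through 4 as in step 2) would be added to purchased 2-ethynyl-1,3,5-trimethoxybenzene to give 3-pentadecyl-5-(2,4,6-trimethoxyphenyl)isoxazole F1. NBS (2 equiv) would brominate the two open positions of the activated ring to give 5-(3,5-dibromo-2,4,6-trimethoxyphenyl)-3-pentadecylisoxazole F2. A double Suzuki–Miyaura methylation (MeB(OH)2, Pd(OAc)2, SPhos, K3PO4) would give 3-pentadecyl-5-(2,4,6-trimethoxy-3,5-dimethylphenyl)isoxazole F3, and BBr3 would free the three phenols. The route is rejoined at 15.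

Step 4. Proton transfer may replace acylation: the CH2 of 11 is activated by the acyl group and the isoxazole, and the dianion 12 is strongly basic, so enolisation of 11 (and ketene-derived by-products), together with premature lactonisation of 13 on work-up, could lower conversion. Fallback: the C5–C6 bond would be made by aldol addition and the ketone restored afterwards. Setting out from 9, CDI and then MeNHOMe·HCl would give N-methoxy-N-methyl-2-(3-pentadecylisoxazol-5-yl)acetamide F4. i-Bu2AlH at −78 °C would give (3-pentadecylisoxazol-5-yl)acetaldehyde F5, used at once. Addition of F5 to the dianion 12 at −78 °C, where carbonyl addition is faster than enolisation, would give methyl 5-hydroxy-2,4-dimethyl-3-oxo-6-(3-pentadecylisoxazol-5-yl)hexanoate F6, and Dess–Martin periodinane would oxidise F6 to the diketo ester. The route is rejoined at 13.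

Step 2. Dimerisation of the unhindered aliphatic nitrile oxide to the furoxan may outrun cycloaddition to the only moderately reactive enol acetate, and elimination of acetic acid from 6 may be incomplete. Fallback: the acetic acid side chain would come in with a terminal alkyne, so no elimination and no lateral metalation are needed. Setting out from 2, the nitrile oxide 5 would be trapped with excess but-3-yn-1-ol to give 2-(3-pentadecylisoxazol-5-yl)ethanol F7, and TEMPO/PhI(OAc)2 in MeCN/H2O would oxidise F7 to the acid. The route is rejoined at 9, which replaces steps 2 and 3.

Step 6. The reduction may stall or the electron-rich triol may degrade: binding of the free phloroglucinol to molybdenum, incomplete N–O cleavage at the hindered aryl isoxazole, and oxidation of 15 or 16 during removal of the metal residues are the likely processes. Fallback: the phenols would be capped and the N–O bond cleaved by catalytic hydrogenolysis. Setting out from 15, Ac2O/pyridine would give 2,4-dimethyl-6-(3-pentadecylisoxazol-5-yl)benzene-1,3,5-triyl triacetate F8. H2 over Pd/C in EtOH would give 2-[(Z)-3-aminooctadec-2-enoyl]-4,6-dimethylbenzene-1,3,5-triyl triacetate F9. HCl in MeOH at 60 °C would then remove the acetates and close the pyranone. The route is rejoined at 17.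

## Further compounds

F1 | step 5 | 3-pentadecyl-5-(2,4,6-trimethoxyphenyl)isoxazole | CCCCCCCCCCCCCCCc1cc(on1)-c1c(OC)cc(OC)cc1OC
F2 | step 5 | 5-(3,5-dibromo-2,4,6-trimethoxyphenyl)-3-pentadecylisoxazole | CCCCCCCCCCCCCCCc1cc(on1)-c1c(OC)c(Br)c(OC)c(Br)c1OC
F3 | step 5 | 3-pentadecyl-5-(2,4,6-trimethoxy-3,5-dimethylphenyl)isoxazole | CCCCCCCCCCCCCCCc1cc(on1)-c1c(OC)c(C)c(OC)c(C)c1OC
F4 | step 4 | N-methoxy-N-methyl-2-(3-pentadecylisoxazol-5-yl)acetamide | CON(C)C(=O)Cc1cc(CCCCCCCCCCCCCCC)no1
F5 | step 4 | (3-pentadecylisoxazol-5-yl)acetaldehyde | O=CCc1cc(CCCCCCCCCCCCCCC)no1
F6 | step 4 | methyl 5-hydroxy-2,4-dimethyl-3-oxo-6-(3-pentadecylisoxazol-5-yl)hexanoate (diastereomer mixture) | COC(=O)C(C)C(=O)C(C)C(O)Cc1cc(CCCCCCCCCCCCCCC)no1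
F7 | step 2 | 2-(3-pentadecylisoxazol-5-yl)ethanol | OCCc1cc(CCCCCCCCCCCCCCC)no1
F8 | step 6 | 2,4-dimethyl-6-(3-pentadecylisoxazol-5-yl)benzene-1,3,5-triyl triacetate | CCCCCCCCCCCCCCCc1cc(on1)-c1c(OC(C)=O)c(C)c(OC(C)=O)c(C)c1OC(C)=O
F9 | step 6 | 2-[(Z)-3-aminooctadec-2-enoyl]-4,6-dimethylbenzene-1,3,5-triyl triacetate | CCCCCCCCCCCCCCC/C(N)=C/C(=O)c1c(OC(C)=O)c(C)c(OC(C)=O)c(C)c1OC(C)=O
A1 | alternative 1 | 1-[2,4,6-tris(methoxymethoxy)-3,5-dimethylphenyl]octadec-2-yn-1-one | CCCCCCCCCCCCCCCC#CC(=O)c1c(OCOC)c(C)c(OCOC)c(C)c1OCOC
A2 | alternative 1 | 2-iodo-1,3,5-tris(methoxymethoxy)-4,6-dimethylbenzene | COCOc1c(C)c(OCOC)c(C)c(OCOC)c1I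
A3 | alternative 1 | heptadec-1-yne | CCCCCCCCCCCCCCCC#C
A4 | alternative 2 | 5,7-dimethoxy-6,8-dimethyl-2-pentadecylchromen-4-one | CCCCCCCCCCCCCCCc1cc(=O)c2c(OC)c(C)c(OC)c(C)c2o1
A5 | alternative 2 | 3,5-dimethoxy-2,4-dimethyl-6-[(triphenyl-λ5-phosphanylidene)acetyl]phenyl hexadecanoate | CCCCCCCCCCCCCCCC(=O)Oc1c(C)c(OC)c(C)c(OC)c1C(=O)C=P(c1ccccc1)(c1ccccc1)c1ccccc1
A6 | alternative 3 | 7-ethoxy-5-hydroxy-6,8-dimethyl-2-pentadecylchromen-4-one | CCCCCCCCCCCCCCCc1cc(=O)c2c(O)c(C)c(OCC)c(C)c2o1
A7 | alternative 3 | 3-ethoxy-2,4-dimethyl-4-(4-oxo-6-pentadecyl-4H-pyran-2-yl)cyclobut-2-en-1-one (racemic) | O=C1C(C)=C(OCC)C1(C)c1cc(=O)cc(CCCCCCCCCCCCCCC)o1
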